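**Plan**

Numbering: flavanone atoms unprimed (its catechol ring B primed), flavone atoms double-primed, the 4-hydroxyphenyl ring triple-primed.
Retrosynthesis: cut O1–C2 and C2–C3 of the flavanone (oxa-Michael, Knoevenagel) to a ring B aldehyde and a phloroacetophenone beta-ketoester; cut O1''–C2'' and C4''–C4a'' of the flavone (amino-enone closure, acetylide addition); cut C5''–C6'' and C7''–C8'' of flavone ring A to a ring B aryl siloxyalkyne and a 3-alkoxycyclobutenone.
Enabling feature: flavone ring A bears oxygen on C5'', C7'' and C8a'', with C2' of ring B on C6'' between O5'' and O7''. A vinylketene carbonyl (O5''), an aryl siloxyalkyne (C6'', O7'') and a 3-alkoxy group (O8a'') give exactly this ring, with three differently protected oxygens.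
Forward order: ring B alkyne, flavone ring A by benzannulation, formylation at C4a'', flavone ring C, the flavanone heterocycle onto a preformed phloroglucinol ring, global debenzylation.
Stereochemistry: the only stereocentre, C2 (S), is set by a cinchona-thiourea-catalysed oxa-Michael ring closure and meets no base afterwards.

Key step: step 7

Assumption: the C2'–C6'' biaryl axis is not defined in the target structure, so it is left uncontrolled and only C2 is set.
Assumption: the quinidine-derived thiourea is taken to give the 2S series; should the sense be opposite, the quinine-derived pseudoenantiomer is used in the same way.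
Abbreviations: ArB = 2,3-bis(benzyloxy)-6-(1,3-dioxolan-2-yl)phenyl; Fl = 5,7-bis(benzyloxy)-2-[4-(benzyloxy)phenyl]-4-oxo-4H-chromen-6-yl.

**Route**

Step 1
Reactants: 1 2-bromo-3-hydroxy-4-methoxybenzaldehyde
Product: 2 2-bromo-3,4-dihydroxybenzaldehyde
Conditions: BBr3, CH2Cl2, −78 °C → rt; H2O quench
Reagents that add atoms: none
Why: Lewis-acid cleavage of an aryl methyl ether (BBr3 demethylation), which an aryl bromide and an aldehyde tolerate, frees the catechol so that hydrogenolysable groups can be used from the start.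

Step 2
Reactants: 2 2-bromo-3,4-dihydroxybenzaldehyde
Product: 3 3,4-bis(benzyloxy)-2-bromobenzaldehyde
Conditions: BnBr, K2CO3, DMF, 60 °C
Reagents that add atoms: benzyl bromide, BrCc1ccccc1
Why: Williamson etherification of both phenols installs benzyl ethers that should survive every later step and fall in the final hydrogenolysis.

Step 3
Reactants: 3 3,4-bis(benzyloxy)-2-bromobenzaldehyde; 4 ethynyltrimethylsilane
Product: 5 3,4-bis(benzyloxy)-2-[(trimethylsilyl)ethynyl]benzaldehyde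
Conditions: Pd(PPh3)2Cl2 (5 mol %), CuI (10 mol %), Et3N, THF, 65 °C
Reagents that add atoms: none
Why: Sonogashira coupling, in which oxidative addition into the flanked C–Br bond is helped by the ortho formyl group.

Step 4
Reactants: 5 3,4-bis(benzyloxy)-2-[(trimethylsilyl)ethynyl]benzaldehyde
Product: 7 2-[3,4-bis(benzyloxy)-2-ethynylphenyl]-1,3-dioxolane, via the trimethylsilyl alkyne dioxolane 6 (not isolated)
Conditions: HOCH2CH2OH, TsOH·H2O (cat.), PhH, reflux (Dean–Stark); then K2CO3, MeOH, rt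
Reagents that add atoms: ethylene glycol, OCCO
Why: Acid-catalysed acetalisation with azeotropic water removal masks the ring B aldehyde as a dioxolane (chosen over an acyclic acetal because it should not exchange with the neighbouring phenol formed in step 7), and carbonate methanolysis then removes the alkynyl silyl group.

Step 5
Reactants: 7 2-[3,4-bis(benzyloxy)-2-ethynylphenyl]-1,3-dioxolane
Product: 10 [(ArB-ethynyl)oxy]triisopropylsilane, via lithium acetylide 8 (not isolated), via lithium ynolate 9 (not isolated)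
Conditions: n-BuLi, THF, −78 °C; t-BuOOLi (from t-BuOOH, LiN(SiMe3)2), −78 → 0 °C; TIPSOTf, −78 → 0 °C
Reagents that add atoms: tert-butyl hydroperoxide, CC(C)(C)OO; triisopropylsilyl trifluoromethanesulfonate, CC(C)[Si](OS(=O)(=O)C(F)(F)F)(C(C)C)C(C)C
Why: Oxygen transfer from lithium tert-butyl peroxide to a lithium acetylide gives the ynolate and a bulky silyl triflate traps it on oxygen, a sequence established for aryl acetylenes that acts only at the unhindered alkyne terminus (hence preferred to an ester homologation at the crowded ring carbon).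

Step 6
Reactants: 11 3-ethoxycyclobut-2-en-1-one
Product: 12 3-(allyloxy)cyclobut-2-en-1-one
Conditions: allyl alcohol (excess), CSA (cat.), PhH, 40 °C, EtOH removed under reduced pressure
Reagents that add atoms: allyl alcohol, C=CCO
Why: Acid-catalysed alkoxy exchange of a vinylogous ester by addition–elimination at C3, pulled to the allyl ether by excess allyl alcohol and removal of ethanol, and run well below the temperature of electrocyclic ring opening.

Step 7
Reactants: 10 [(ArB-ethynyl)oxy]triisopropylsilane; 12 3-(allyloxy)cyclobut-2-en-1-one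
Product: 17 5-(allyloxy)-2-ArB-3-(triisopropylsilyloxy)phenol, via vinylketene 3-(allyloxy)buta-1,3-dien-1-one 13 (not isolated), via 4-[1-(allyloxy)vinyl]-2-ArB-3-(triisopropylsilyloxy)cyclobut-2-en-1-one 14 (not isolated), via dienylketene 5-(allyloxy)-2-ArB-3-(triisopropylsilyloxy)hexa-1,3,5-trien-1-one 15 (not isolated), via 5-(allyloxy)-2-ArB-3-(triisopropylsilyloxy)cyclohexa-2,4-dien-1-one 16 (not isolated)
Conditions: 12 (1.5 equiv), PhMe (0.4 M), 80 → 110 °C, Ar
Reagents that add atoms: none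
Why: Danheiser benzannulation of a cyclobutenone with a siloxyalkyne: 12 opens by 4π electrocyclic cleavage to vinylketene 13, whose ketene carbon is attacked by the nucleophilic aryl-bearing carbon of the ynol ether in a regiospecific [2+2] cycloaddition (C5''–C6'' and C7''–C8'' form) to give 14. A second 4π opening gives dienylketene 15, and flavone ring A closes by thermal 6π electrocyclisation between the ketene carbon and the terminal methylene (C5''–C4a'', the bond the first ring opening had broken), followed by tautomerisation of dienone 16 to the phenol. The closest precedent is the synthesis of resorcinol monosilyl ethers from alkyl siloxyalkynes and 3-substituted cyclobutenones. No stereocentre is formed, since the sp3 carbon of 14 is lost on aromatisation. The step needs regiocontrol only, and the push–pull polarity of ketene and ynol ether secures it: the ketene oxygen becomes the free hydroxyl O5'', the silyl ether is O7'', both flank the ring B substituent on C6'', and the allyl ether O8a'' lies para to it. The two ortho substituents of ring B are the main burden, so the compact dioxolane is used and the small ketene precursor is taken in excess.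

Step 8
Reactants: 17 5-(allyloxy)-2-ArB-3-(triisopropylsilyloxy)phenol
Product: 19 6-(allyloxy)-3-ArB-2-hydroxy-4-(triisopropylsilyloxy)benzaldehyde, via the 6-(hydroxymethyl)phenol 18 (not isolated)
Conditions: MgCl2, Et3N, (CH2O)n, MeCN, reflux; pH 6 buffer work-up
Reagents that add atoms: paraformaldehyde (as formaldehyde), C=O
Why: Magnesium-mediated ortho-formylation (Casnati–Skattebøl reaction): the magnesium phenoxide delivers formaldehyde to the only free ortho position, C4a'', a second formaldehyde oxidises the benzylic alkoxide to the aldehyde, and the buffered work-up keeps the dioxolane.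

Step 9
Reactants: 19 6-(allyloxy)-3-ArB-2-hydroxy-4-(triisopropylsilyloxy)benzaldehyde
Product: 21 6-(allyloxy)-3-ArB-2,4-bis(benzyloxy)benzaldehyde, via the 2-benzyl ether 4-silyl ether 20 (not isolated)
Conditions: BnBr, K2CO3, DMF, 50 °C; then CsF, rt
Reagents that add atoms: benzyl bromide, BrCc1ccccc1
Why: Williamson benzylation of the chelated phenol, then fluoride cleavage of the aryl silyl ether with in situ benzylation of the phenoxide, puts the same hydrogenolysable group on O5'' and O7'' and leaves only O8a'' as an allyl ether.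

Step 10
Reactants: 21 6-(allyloxy)-3-ArB-2,4-bis(benzyloxy)benzaldehyde; 22 1-(benzyloxy)-4-ethynylbenzene
Product: 24 1-[6-(allyloxy)-3-ArB-2,4-bis(benzyloxy)phenyl]-3-[4-(benzyloxy)phenyl]prop-2-yn-1-ol (carbinol centre uncontrolled), via lithium [4-(benzyloxy)phenyl]acetylide 23 (not isolated)
Conditions: 22, n-BuLi, THF, −78 °C; then 21, −78 → 0 °C
Reagents that add atoms: none
Why: 1,2-Addition of a lithium acetylide to a non-enolisable aldehyde; the new carbinol centre need not be controlled because the next step oxidises it.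

Step 11
Reactants: 24 the propargylic alcohol
Product: 25 1-[6-(allyloxy)-3-ArB-2,4-bis(benzyloxy)phenyl]-3-[4-(benzyloxy)phenyl]prop-2-yn-1-one
Conditions: MnO2, CH2Cl2, rt
Reagents that add atoms: none
Why: MnO2 oxidation of a benzylic propargylic alcohol to the ynone under neutral conditions that leave acetal, allyl and benzyl ethers alone.

Step 12
Reactants: 25 the ynone
Product: 28 5,7-bis(benzyloxy)-2-[4-(benzyloxy)phenyl]-6-ArB-4H-chromen-4-one, via the 3-morpholino enone allyl ether 26 (not isolated), via the 3-morpholino enone phenol 27 (not isolated)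
Conditions: Pd(PPh3)4 (5 mol %), morpholine (5 equiv), THF, rt → 60 °C
Reagents that add atoms: none
Why: Morpholine adds to the ynone to give a beta-amino enone, zerovalent palladium transfers the allyl group from O8a'' to morpholine (Tsuji–Trost deallylation), and the freed phenol displaces the amine by addition–elimination, so only the six-membered pyranone (flavone, not aurone) can form and only through O8a''.

Step 13
Reactants: 28 the flavone dioxolane
Product: 29 3,4-bis(benzyloxy)-2-Fl-benzaldehyde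
Conditions: 1 M HCl, THF, rt
Reagents that add atoms: water, O
Why: Acid-catalysed acetal hydrolysis; the benzyl ethers and the fully O-protected flavone are stable to dilute acid.

Step 14
Reactants: 30 1-(2,4,6-trihydroxyphenyl)ethan-1-one
Product: 31 1-[2,4-bis(benzyloxy)-6-hydroxyphenyl]ethan-1-one
Conditions: BnBr (2.1 equiv), K2CO3, DMF, rt
Reagents that add atoms: benzyl bromide, BrCc1ccccc1
Why: Williamson etherification in which the hydroxyl hydrogen-bonded to the ketone is the least nucleophilic and stays free.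

Step 15
Reactants: 31 1-[2,4-bis(benzyloxy)-6-hydroxyphenyl]ethan-1-one
Product: 33 tert-butyl 3-[2,4-bis(benzyloxy)-6-hydroxyphenyl]-3-oxopropanoate, via the dilithium enolate phenoxide 32 (not isolated)
Conditions: LiN(SiMe3)2 (3.3 equiv), THF, −78 °C; Boc2O, −78 → 0 °C
Reagents that add atoms: di-tert-butyl dicarbonate, CC(C)(C)OC(=O)OC(=O)OC(C)(C)C
Why: Claisen-type C-acylation, in which the enolate carbon of the dianion is far more nucleophilic than the chelated phenoxide and the third equivalent of base absorbs the acidic product.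

Step 16
Reactants: 29 3,4-bis(benzyloxy)-2-Fl-benzaldehyde; 33 the beta-ketoester
Product: 34 tert-butyl 2-[2,4-bis(benzyloxy)-6-hydroxybenzoyl]-3-[3,4-bis(benzyloxy)-2-Fl-phenyl]prop-2-enoate (E/Z mixture)
Conditions: piperidine (cat.), AcOH (cat.), PhMe, 4 Å MS, rt → 40 °C
Reagents that add atoms: none
Why: Knoevenagel condensation under piperidinium acetate catalysis; the ester is the activating and catalyst-binding group for the next step and the alkene mixture is used as such.

Step 17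
Reactants: 34 the alkylidene beta-ketoester
Product: 36 (2S)-5,7-bis(benzyloxy)-2-[3,4-bis(benzyloxy)-2-Fl-phenyl]chroman-4-one, via the tert-butyl (2S)-4-oxochromane-3-carboxylate 35 (not isolated)
Conditions: 9-amino-9-deoxy-epi-quinidine 3,5-bis(trifluoromethyl)phenyl thiourea (10 mol %), PhMe, −25 °C; then TsOH·H2O, 80 °C
Reagents that add atoms: none
Why: Enantioselective intramolecular oxa-Michael addition under bifunctional catalysis, in which the thiourea binds the beta-ketoester while the quinuclidine activates the phenol so that oxygen attacks one face of the alkylidene and sets C2 as S; acidolysis of the tert-butyl ester and decarboxylation then remove the activating group without touching C2.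

Step 18
Reactants: 36 the heptabenzyl (2S)-flavanone
Product: 37 (2S)-2-{2-[5,7-dihydroxy-2-(4-hydroxyphenyl)-4-oxo-4H-chromen-6-yl]-3,4-dihydroxyphenyl}-5,7-dihydroxychroman-4-one
Conditions: H2 (1 atm), Pd/C, EtOAc/MeOH, rt
Reagents that add atoms: none
Why: Catalytic hydrogenolysis of all seven benzyl ethers under neutral conditions, which should neither open the flavanone ring nor epimerise C2.

**Compound list**

1 | 2-bromo-3-hydroxy-4-methoxybenzaldehyde | O=Cc1ccc(OC)c(O)c1Br | starting material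
2 | 2-bromo-3,4-dihydroxybenzaldehyde | O=Cc1ccc(O)c(O)c1Br | intermediate
3 | 3,4-bis(benzyloxy)-2-bromobenzaldehyde | O=Cc1ccc(OCc2ccccc2)c(OCc2ccccc2)c1Br | intermediate
4 | ethynyltrimethylsilane | C#C[Si](C)(C)C | starting material
5 | 3,4-bis(benzyloxy)-2-[(trimethylsilyl)ethynyl]benzaldehyde | O=Cc1ccc(OCc2ccccc2)c(OCc2ccccc2)c1C#C[Si](C)(C)C | intermediate
6 | (ArB-ethynyl)trimethylsilane (formed in situ) | C[Si](C)(C)C#Cc1c(C2OCCO2)ccc(OCc2ccccc2)c1OCc1ccccc1 | intermediate
7 | 2-[3,4-bis(benzyloxy)-2-ethynylphenyl]-1,3-dioxolane | C#Cc1c(C2OCCO2)ccc(OCc2ccccc2)c1OCc1ccccc1 | intermediate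
8 | lithium acetylide of 7 (formed in situ) | [Li]C#Cc1c(C2OCCO2)ccc(OCc2ccccc2)c1OCc1ccccc1 | intermediate
9 | lithium 2-ArB-ethynolate (formed in situ) | [Li+].[O-]C#Cc1c(C2OCCO2)ccc(OCc2ccccc2)c1OCc1ccccc1 | intermediate
10 | [(ArB-ethynyl)oxy]triisopropylsilane | CC(C)[Si](OC#Cc1c(C2OCCO2)ccc(OCc2ccccc2)c1OCc1ccccc1)(C(C)C)C(C)C | intermediate
11 | 3-ethoxycyclobut-2-en-1-one | CCOC1=CC(=O)C1 | starting material
12 | 3-(allyloxy)cyclobut-2-en-1-one | C=CCOC1=CC(=O)C1 | intermediate
13 | 3-(allyloxy)buta-1,3-dien-1-one (vinylketene, formed in situ) | C=CCOC(=C)C=C=O | intermediate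
14 | 4-[1-(allyloxy)vinyl]-2-ArB-3-(triisopropylsilyloxy)cyclobut-2-en-1-one (racemic, formed in situ) | O=C1C(c2c(C3OCCO3)ccc(OCc3ccccc3)c2OCc2ccccc2)=C(O[Si](C(C)C)(C(C)C)C(C)C)C1C(=C)OCC=C | intermediate
15 | 5-(allyloxy)-2-ArB-3-(triisopropylsilyloxy)hexa-1,3,5-trien-1-one, ketene and vinyl groups cis across C3=C4 (formed in situ) | O=C=C(c1c(C2OCCO2)ccc(OCc2ccccc2)c1OCc1ccccc1)/C(O[Si](C(C)C)(C(C)C)C(C)C)=C\C(=C)OCC=C | intermediate
16 | 5-(allyloxy)-2-ArB-3-(triisopropylsilyloxy)cyclohexa-2,4-dien-1-one (formed in situ) | O=C1CC(OCC=C)=CC(O[Si](C(C)C)(C(C)C)C(C)C)=C1c1c(C2OCCO2)ccc(OCc2ccccc2)c1OCc1ccccc1 | intermediate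
17 | 5-(allyloxy)-2-ArB-3-(triisopropylsilyloxy)phenol | Oc1cc(OCC=C)cc(O[Si](C(C)C)(C(C)C)C(C)C)c1-c1c(C2OCCO2)ccc(OCc2ccccc2)c1OCc1ccccc1 | intermediate
18 | 5-(allyloxy)-2-ArB-6-(hydroxymethyl)-3-(triisopropylsilyloxy)phenol (formed in situ) | OCc1c(O)c(-c2c(C3OCCO3)ccc(OCc3ccccc3)c2OCc2ccccc2)c(O[Si](C(C)C)(C(C)C)C(C)C)cc1OCC=C | intermediate
19 | 6-(allyloxy)-3-ArB-2-hydroxy-4-(triisopropylsilyloxy)benzaldehyde | O=Cc1c(O)c(-c2c(C3OCCO3)ccc(OCc3ccccc3)c2OCc2ccccc2)c(O[Si](C(C)C)(C(C)C)C(C)C)cc1OCC=C | intermediate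
20 | 6-(allyloxy)-3-ArB-2-(benzyloxy)-4-(triisopropylsilyloxy)benzaldehyde (formed in situ) | O=Cc1c(OCc2ccccc2)c(-c2c(C3OCCO3)ccc(OCc3ccccc3)c2OCc2ccccc2)c(O[Si](C(C)C)(C(C)C)C(C)C)cc1OCC=C | intermediate
21 | 6-(allyloxy)-3-ArB-2,4-bis(benzyloxy)benzaldehyde | O=Cc1c(OCc2ccccc2)c(-c2c(C3OCCO3)ccc(OCc3ccccc3)c2OCc2ccccc2)c(OCc2ccccc2)cc1OCC=C | intermediate
22 | 1-(benzyloxy)-4-ethynylbenzene | C#Cc1ccc(OCc2ccccc2)cc1 | starting material
23 | lithium [4-(benzyloxy)phenyl]acetylide (formed in situ) | [Li]C#Cc1ccc(OCc2ccccc2)cc1 | intermediate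
24 | 1-[6-(allyloxy)-3-ArB-2,4-bis(benzyloxy)phenyl]-3-[4-(benzyloxy)phenyl]prop-2-yn-1-ol (carbinol centre uncontrolled) | OC(C#Cc1ccc(OCc2ccccc2)cc1)c1c(OCc2ccccc2)c(-c2c(C3OCCO3)ccc(OCc3ccccc3)c2OCc2ccccc2)c(OCc2ccccc2)cc1OCC=C | intermediate
25 | 1-[6-(allyloxy)-3-ArB-2,4-bis(benzyloxy)phenyl]-3-[4-(benzyloxy)phenyl]prop-2-yn-1-one | O=C(C#Cc1ccc(OCc2ccccc2)cc1)c1c(OCc2ccccc2)c(-c2c(C3OCCO3)ccc(OCc3ccccc3)c2OCc2ccccc2)c(OCc2ccccc2)cc1OCC=C | intermediate
26 | 1-[6-(allyloxy)-3-ArB-2,4-bis(benzyloxy)phenyl]-3-[4-(benzyloxy)phenyl]-3-morpholinoprop-2-en-1-one (formed in situ) | O=C(C=C(N1CCOCC1)c1ccc(OCc2ccccc2)cc1)c1c(OCc2ccccc2)c(-c2c(C3OCCO3)ccc(OCc3ccccc3)c2OCc2ccccc2)c(OCc2ccccc2)cc1OCC=C | intermediate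
27 | 1-[3-ArB-2,4-bis(benzyloxy)-6-hydroxyphenyl]-3-[4-(benzyloxy)phenyl]-3-morpholinoprop-2-en-1-one (formed in situ) | O=C(C=C(N1CCOCC1)c1ccc(OCc2ccccc2)cc1)c1c(OCc2ccccc2)c(-c2c(C3OCCO3)ccc(OCc3ccccc3)c2OCc2ccccc2)c(OCc2ccccc2)cc1O | intermediate
28 | 5,7-bis(benzyloxy)-2-[4-(benzyloxy)phenyl]-6-ArB-4H-chromen-4-one | O=c1cc(-c2ccc(OCc3ccccc3)cc2)oc2cc(OCc3ccccc3)c(-c3c(C4OCCO4)ccc(OCc4ccccc4)c3OCc3ccccc3)c(OCc3ccccc3)c12 | intermediate
29 | 3,4-bis(benzyloxy)-2-Fl-benzaldehyde | O=Cc1ccc(OCc2ccccc2)c(OCc2ccccc2)c1-c1c(OCc2ccccc2)cc2oc(-c3ccc(OCc4ccccc4)cc3)cc(=O)c2c1OCc1ccccc1 | intermediate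
30 | 1-(2,4,6-trihydroxyphenyl)ethan-1-one | CC(=O)c1c(O)cc(O)cc1O | starting material
31 | 1-[2,4-bis(benzyloxy)-6-hydroxyphenyl]ethan-1-one | CC(=O)c1c(O)cc(OCc2ccccc2)cc1OCc1ccccc1 | intermediate
32 | dilithium enolate phenoxide of 31 (formed in situ) | [Li+].[Li+].C=C([O-])c1c([O-])cc(OCc2ccccc2)cc1OCc1ccccc1 | intermediate
33 | tert-butyl 3-[2,4-bis(benzyloxy)-6-hydroxyphenyl]-3-oxopropanoate | CC(C)(C)OC(=O)CC(=O)c1c(O)cc(OCc2ccccc2)cc1OCc1ccccc1 | intermediate
34 | tert-butyl 2-[2,4-bis(benzyloxy)-6-hydroxybenzoyl]-3-[3,4-bis(benzyloxy)-2-Fl-phenyl]prop-2-enoate (E/Z mixture) | CC(C)(C)OC(=O)C(=Cc1ccc(OCc2ccccc2)c(OCc2ccccc2)c1-c1c(OCc2ccccc2)cc2oc(-c3ccc(OCc4ccccc4)cc3)cc(=O)c2c1OCc1ccccc1)C(=O)c1c(O)cc(OCc2ccccc2)cc1OCc1ccccc1 | intermediate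
35 | tert-butyl (2S)-5,7-bis(benzyloxy)-2-[3,4-bis(benzyloxy)-2-Fl-phenyl]-4-oxochromane-3-carboxylate (C3 epimerisable, formed in situ) | O=C1C(C(=O)OC(C)(C)C)[C@@H](c2ccc(OCc3ccccc3)c(OCc3ccccc3)c2-c2c(OCc3ccccc3)cc3oc(-c4ccc(OCc5ccccc5)cc4)cc(=O)c3c2OCc2ccccc2)Oc2cc(OCc3ccccc3)cc(OCc3ccccc3)c21 | intermediate
36 | (2S)-5,7-bis(benzyloxy)-2-[3,4-bis(benzyloxy)-2-Fl-phenyl]chroman-4-one | O=C1C[C@@H](c2ccc(OCc3ccccc3)c(OCc3ccccc3)c2-c2c(OCc3ccccc3)cc3oc(-c4ccc(OCc5ccccc5)cc4)cc(=O)c3c2OCc2ccccc2)Oc2cc(OCc3ccccc3)cc(OCc3ccccc3)c21 | intermediate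
37 | (2S)-2-{2-[5,7-dihydroxy-2-(4-hydroxyphenyl)-4-oxo-4H-chromen-6-yl]-3,4-dihydroxyphenyl}-5,7-dihydroxychroman-4-one | O=C1C[C@@H](c2ccc(O)c(O)c2-c2c(O)cc3oc(-c4ccc(O)cc4)cc(=O)c3c2O)Oc2cc(O)cc(O)c21 | target

**Step count and risks**

Total steps: 18. Longest linear sequence: 15 steps (steps 1–5, 7–13 and 16–18, from compound 1).

Steps most likely to fail:

1. Step 7. The capture of the vinylketene by the doubly ortho-substituted aryl ynol ether may be too slow, so that the ketene dimerises or acylates the product phenol. Fallback: make the C2'–C6'' bond by cross-coupling instead of ring synthesis. Setting out from 3, acetalisation (ethylene glycol, TsOH, PhH, reflux) gives 2-[3,4-bis(benzyloxy)-2-bromophenyl]-1,3-dioxolane F1. Bromine–lithium exchange and borylation (n-BuLi, THF, −78 °C; 2-isopropoxy-4,4,5,5-tetramethyl-1,3,2-dioxaborolane) give 2-ArB-4,4,5,5-tetramethyl-1,3,2-dioxaborolane F2. In parallel, commercial apigenin is benzylated at O7 and O4' (BnBr, K2CO3, DMF) to 7-(benzyloxy)-2-[4-(benzyloxy)phenyl]-5-hydroxy-4H-chromen-4-one F3. Iodination ortho to the chelated hydroxyl (I2, TlOAc, CH2Cl2) gives 7-(benzyloxy)-2-[4-(benzyloxy)phenyl]-5-hydroxy-6-iodo-4H-chromen-4-one F4, and benzylation of O5 gives 5,7-bis(benzyloxy)-2-[4-(benzyloxy)phenyl]-6-iodo-4H-chromen-4-one F5. Suzuki–Miyaura coupling of F2 with F5 (Pd(OAc)2, SPhos, K3PO4, PhMe/H2O, 100 °C) rejoins the route at compound 28.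

2. Step 17. Facial selectivity in the oxa-Michael closure may be poor because of the bulky ortho-biaryl substituent at the beta-carbon and the slowly rotating axis; a sluggish Knoevenagel condensation in step 16 is covered by the same detour. Fallback: racemic ring closure and separation of enantiomers. Setting out from 29 and 31, Claisen–Schmidt condensation (KOH, EtOH/THF, rt) gives (E)-1-[2,4-bis(benzyloxy)-6-hydroxyphenyl]-3-[3,4-bis(benzyloxy)-2-Fl-phenyl]prop-2-en-1-one F6. Cyclisation (NaOAc, EtOH, reflux) gives racemic 5,7-bis(benzyloxy)-2-[3,4-bis(benzyloxy)-2-Fl-phenyl]chroman-4-one F7. Preparative chromatography on a polysaccharide chiral stationary phase removes the (2R)-enantiomer F8 and delivers the (2S)-enantiomer, which is compound 36.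

3. Step 6. The strained vinylogous ester may hydrolyse or open under acid instead of exchanging its alkoxy group. Fallback: setting out from 11, cold aqueous acid hydrolysis (TFA/H2O, 0 °C) gives cyclobutane-1,3-dione F9, whose acidic enol is O-allylated under Mitsunobu conditions (allyl alcohol, PPh3, DIAD, THF, 0 °C) to return to compound 12.

Further compounds
F1 | step 7 | 2-[3,4-bis(benzyloxy)-2-bromophenyl]-1,3-dioxolane | Brc1c(C2OCCO2)ccc(OCc2ccccc2)c1OCc1ccccc1
F2 | step 7 | 2-[2,3-bis(benzyloxy)-6-(1,3-dioxolan-2-yl)phenyl]-4,4,5,5-tetramethyl-1,3,2-dioxaborolane | CC1(C)OB(OC1(C)C)c1c(C2OCCO2)ccc(OCc2ccccc2)c1OCc1ccccc1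
F3 | step 7 | 7-(benzyloxy)-2-[4-(benzyloxy)phenyl]-5-hydroxy-4H-chromen-4-one | O=c1cc(-c2ccc(OCc3ccccc3)cc2)oc2cc(OCc3ccccc3)cc(O)c12
F4 | step 7 | 7-(benzyloxy)-2-[4-(benzyloxy)phenyl]-5-hydroxy-6-iodo-4H-chromen-4-one | O=c1cc(-c2ccc(OCc3ccccc3)cc2)oc2cc(OCc3ccccc3)c(I)c(O)c12
F5 | step 7 | 5,7-bis(benzyloxy)-2-[4-(benzyloxy)phenyl]-6-iodo-4H-chromen-4-one | O=c1cc(-c2ccc(OCc3ccccc3)cc2)oc2cc(OCc3ccccc3)c(I)c(OCc3ccccc3)c12
F6 | step 17 | (E)-1-[2,4-bis(benzyloxy)-6-hydroxyphenyl]-3-[3,4-bis(benzyloxy)-2-Fl-phenyl]prop-2-en-1-one | O=C(/C=C/c1ccc(OCc2ccccc2)c(OCc2ccccc2)c1-c1c(OCc2ccccc2)cc2oc(-c3ccc(OCc4ccccc4)cc3)cc(=O)c2c1OCc1ccccc1)c1c(O)cc(OCc2ccccc2)cc1OCc1ccccc1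
F7 | step 17 | racemic 5,7-bis(benzyloxy)-2-[3,4-bis(benzyloxy)-2-Fl-phenyl]chroman-4-one | O=C1CC(c2ccc(OCc3ccccc3)c(OCc3ccccc3)c2-c2c(OCc3ccccc3)cc3oc(-c4ccc(OCc5ccccc5)cc4)cc(=O)c3c2OCc2ccccc2)Oc2cc(OCc3ccccc3)cc(OCc3ccccc3)c21
F8 | step 17 | (2R)-5,7-bis(benzyloxy)-2-[3,4-bis(benzyloxy)-2-Fl-phenyl]chroman-4-one | O=C1C[C@H](c2ccc(OCc3ccccc3)c(OCc3ccccc3)c2-c2c(OCc3ccccc3)cc3oc(-c4ccc(OCc5ccccc5)cc4)cc(=O)c3c2OCc2ccccc2)Oc2cc(OCc3ccccc3)cc(OCc3ccccc3)c21
F9 | step 6 | cyclobutane-1,3-dione | O=C1CC(=O)C1
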